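## Analysis of the target

Ciwujiatone is a 2,3,4-trisubstituted oxolane (ring atoms O1, C2, C3, C4, C5). C2 carries a 4-hydroxy-3,5-dimethoxyphenyl group, C3 a hydroxymethyl group (carbon C6), C4 a 4-hydroxy-3,5-dimethoxybenzoyl group (carbonyl carbon C7), and C5 is a methylene group. The three stereocentres are contiguous and, in this numbering, (2S,3R,4R): the aryl group on C2 is trans to C6 on C3, and C6 is cis to C7 on C4. C4–H is α to the ketone and O1 is β to it through C5, so base can epimerise C4 to the all-trans isomer or open the ring by β-elimination. The C2–O1 bond is a benzylic ether on a para-oxygenated ring and is labile to acid, and the two free phenols are easily oxidised. The difficulty is that the cis C3/C4 relation has to be made under kinetic control and then kept, while two neighbouring carbon substituents of different oxidation level are told apart and the whole is obtained as one enantiomer. The strategy rests on C6 and C7 sitting on adjacent ring carbons on the same face. They can be delivered together as the two carbons of a ketene across a C3=C4 double bond, in a four-membered ring that can only be cis-fused; the C6–C7 bond of that ring is not in the target and is cut afterwards.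

## Retrosynthetic reasoning

**20 to 19.** The last operation cuts only two O–Si bonds. The phenols stay silylated to the end because free phenols of this type are oxidised easily and would consume base and organometallic reagents. A buffered desilylation needs neither the base that C4 does not tolerate nor the acid that the C2–O1 bond does not tolerate.

**19 to 15 and 18.** The C7–aryl bond is cut. The ketone and the primary alcohol of 19 are drawn back into one function, the γ-lactone of 15 that spans C6–O–C7, so one addition of aryllithium 18 to C7 releases both. While the lactone is closed, its cis fusion to the oxolane holds C4, so the epimerisable hydroxy ketone appears only two steps before the end. 18 comes from aryl bromide 17 by halogen–metal exchange, and 17 from bromophenol 16 by silylation.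

**15 to 13, 12 and 11.** The C6–O bond of the lactone is traced to the aldehyde of 13; reduction gives hydroxy ester 14, which can lactonise only because C6 and C7 are cis. The aldehyde is the hydrolysed form of the dichloromethyl group of 12. Ester 12 is what forms when the C6–C7 bond of dichlorocyclobutanone 11 is broken by an alkoxide (haloform-type cleavage). The cut is made there because it turns one ketone into two differentiated carbons in one move: C7 leaves at the acid level on C4 and C6 at the aldehyde level on C3, which is the order needed for a ketone at C7 and an alcohol at C6.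

**11 to 8 and 10.** This is the key disconnection: C3–C6 and C4–C7 are cut together, giving the 2-aryl-2,5-dihydrofuran 8 and dichloroketene 10 (made in the flask from trichloroacetyl chloride 9). A stepwise introduction of the two carbons would have to control a cis relation on a flexible five-membered ring against the thermodynamic preference. The (2+2) cycloaddition makes both bonds on one face, so cis is enforced. The forward reaction only has to choose the face (set by the C2 aryl group) and, less critically, the orientation of the ketene.

**8 to 7, 5 and 6.** The C3=C4 bond is opened by a retro ring-closing metathesis to diene 7, and the O1–C5 bond of 7 is cut to allylic alcohol 5 and allyl bromide 6. This leaves a precursor with a single stereocentre, C2, which is never touched again.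

**5 to 4, 2, 3 and 1.** Alcohol 5 is the slow-reacting enantiomer of racemic 4 in a kinetic resolution. 4 is cut at C2–C3 into aldehyde 2 and vinylmagnesium bromide 3, and 2 is the silyl ether of syringaldehyde 1.

## Alternatives that were turned down

**Alternative 1:** carbonyl ylide (3+2) onto a chiral alkoxybutenolide.
- Disconnection: C2–C3 and C4–C5, so the oxolane itself is made by a 1,3-dipolar cycloaddition.
- Forward key step: fluoride removes the silyl group of the α-chloro (trimethylsilyl)methyl ether A3 and chloride leaves. The unstabilised carbonyl ylide A4 then adds across the C=C bond of the menthyloxybutenolide A2, anti to the menthyloxy group. The product is the bicyclic lactone acetal A1, with C6 as lactone carbonyl and C7 as acetal carbon.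
- For it: the ring and all three ring stereocentres arise in one convergent step, and the absolute configuration comes from a cheap auxiliary rather than from a resolution that gives away half of the material. On both points it is stronger than the chosen route.
- Against it:
  - A3 is an ionisable α-chloro benzylic ether of an electron-rich aldehyde, hard to make and to keep.
  - A4 has no stabilising group and can close to an oxirane or dimerise before it meets A2.
  - The face of A2 is well controlled, but the C2 configuration relative to C3 depends on ylide geometry and on the endo or exo placement of the aryl group, with no rigid control element.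
  - In A1, C6 and C7 are at the acid and aldehyde levels, the reverse of what the target needs. The acetal must be unmasked, the aryl group added to C7, C6 reduced, C7 reoxidised, and auxiliary and allyl ether removed, so the route is not shorter.
- Comparison: the chosen strategy fixes C2 before the key step and gets the cis C3/C4 relation from geometry, not from a transition-state preference.

**Alternative 2:** oxocarbenium–enol ether bicyclisation.
- Disconnection: C4–C5, with the ketone masked as the enol ether of a 5-aryl-2,3-dihydrofuran.
- Forward key step: Me3SiOTf ionises the methoxymethyl ether on O1 of A6. The enol ether carbon C4 attacks the new oxocarbenium carbon (the future C5) and closes the oxolane cis-fused. Water adds at C7, and the hemiketal opens to the bis-silyl ether A5 of the target.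
- For it: this has the best step economy of the four, and here it is clearly stronger. A5 is one deprotection from ciwujiatone, and the cis C3/C4 relation follows from the bicyclic intermediate.
- Against it:
  - A6 must already hold C2 and C3 in the right relative and absolute configuration next to an acid-labile enol ether, so the stereochemical problem moves into the precursor.
  - The closure forms a five-membered ring with the C=O(+) bond inside it (5-endo type), which is geometrically unfavourable.
  - The same Lewis acid can ionise the benzylic C2–O1 bond of the para-silyloxy aryl group, or protonate the enol ether.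
  - The epimerisable β-alkoxy ketone is formed in acid.
- Comparison: the chosen strategy runs its risky step on a simple substrate with one stereocentre under nearly neutral conditions, and pays with five more steps after it.

**Alternative 3:** silicon-tethered radical delivery of C6.
- Disconnection: C3–C6 only, with C7 and its aryl group already on C4 of a 2,5-dihydrofuran.
- Forward key step: Bu3SnH and an initiator turn the (bromomethyl)dimethylsilyl ether A8 into a silylmethyl radical, which adds 6-endo to C3. The radical at C4 takes a hydrogen atom to give the cis-fused oxasilinane A7. Tamao–Fleming oxidation, oxidation of the benzylic alcohol and desilylation would follow.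
- For it: neutral radical conditions spare the benzylic ether and the silyl ethers, the tether guarantees that C6 goes to C3, and no organometallic reagent has to add to a lactone. In functional-group tolerance it is as strong or stronger.
- Against it:
  - A8 is a 2,4-disubstituted dihydrofuran with a carbinol centre at C7, longer to make than 8. That centre is destroyed later but still steers the face at which the tether reaches C3, so it must be matched to C2.
  - 5-exo attack at C4 competes with the 6-endo mode.
  - C4 is set by hydrogen-atom transfer in a six/five ring system where cis and trans fusion are both possible, so the cis relation is a preference, not a necessity.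
  - It needs stoichiometric tin and three further steps.
- Comparison: the chosen strategy forms both C–C bonds in one step and gets cis from the four-membered ring.

Key step: step 6

Remark on the chemistry: the phenols are carried as triisopropylsilyl ethers, not tert-butyldimethylsilyl ethers, because an aryl silyl ether has to survive NaH, methoxide and an aryllithium and still leave with fluoride. 4-Bromo-2,6-dimethoxyphenol is taken to be commercially available. In the names below Ar = 3,5-dimethoxy-4-[(triisopropylsilyl)oxy]phenyl; O1, C2–C5, C6 and C7 are the labels of the analysis.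

## Route

Step 1
Reactants: 1 syringaldehyde (4-hydroxy-3,5-dimethoxybenzaldehyde)
Product: 2 3,5-dimethoxy-4-[(triisopropylsilyl)oxy]benzaldehyde (Ar–CHO)
Conditions: i-Pr3SiCl, imidazole, DMAP (cat.), DMF, 40 °C
Reagents that add atoms: triisopropylsilyl chloride, CC(C)[Si](Cl)(C(C)C)C(C)C
Why: Silylation of a phenol; the bulky silyl group, further shielded by the two ortho methoxy groups, is chosen to outlast the basic and nucleophilic steps that follow.

Step 2
Reactants: 2 Ar–CHO; 3 vinylmagnesium bromide
Product: 4 rac-1-Ar-prop-2-en-1-ol
Conditions: THF, −78 to 0 °C; aq. NH4Cl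
Reagents that add atoms: none
Why: Grignard 1,2-addition to an aryl aldehyde forms the C2–C3 bond; the alcohol is racemic at this stage.

Step 3
Reactants: 4 rac-1-Ar-prop-2-en-1-ol
Product: 5 (S)-1-Ar-prop-2-en-1-ol
Conditions: Ti(OiPr)4 (cat.), L-(+)-diisopropyl tartrate, t-BuOOH (0.6 equiv), 4 Å molecular sieves, CH2Cl2, −20 °C
Reagents that add atoms: none
Why: Sharpless kinetic resolution of a secondary allylic alcohol: with L-(+)-tartrate the (R)-enantiomer should be epoxidised much faster (to the anti epoxy alcohol), leaving the (S)-enantiomer, whose centre becomes C2 of the target. The configuration of 5 would be confirmed (for example as its MTPA esters) before going on; the antipodal tartrate would give the other enantiomer.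

Step 4
Reactants: 5 (S)-1-Ar-prop-2-en-1-ol; 6 allyl bromide
Product: 7 (S)-3-(allyloxy)-3-Ar-prop-1-ene (allyl ether of 5)
Conditions: NaH, Bu4NI (cat.), THF, 0 °C to rt
Reagents that add atoms: none
Why: Williamson ether synthesis on the alkoxide; no bond to the stereocentre is broken, so the configuration is kept.

Step 5
Reactants: 7 allyl ether of 5
Product: 8 (2S)-2-Ar-2,5-dihydrofuran
Conditions: RuCl2(=CHPh)(PCy3)(H2IMes) (second-generation Grubbs catalyst, 2 mol%), CH2Cl2, 40 °C
Reagents that add atoms: none
Why: Ring-closing metathesis of two terminal alkenes to a five-membered cyclic allylic ether, driven by loss of ethene; C2 is not involved.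

Step 6
Reactants: 8 (2S)-2-Ar-2,5-dihydrofuran; 9 trichloroacetyl chloride
Product: 11 (1S,2S,5R)-2-Ar-7,7-dichloro-3-oxabicyclo[3.2.0]heptan-6-one, via dichloroketene 10 (not isolated)
Conditions: Zn–Cu couple, DME, Et2O, slow addition of 9, 25–35 °C
Reagents that add atoms: none
Why: Zn removes two chlorine atoms from 9 to give dichloroketene 10, which adds to the C3=C4 bond of 8 in a concerted, asynchronous (2+2) cycloaddition: the electrophilic carbonyl carbon C7 bonds in advance to C4 and the CCl2 carbon C6 follows at C3. The closest known reaction type is the addition of dichloroketene to cyclopentene and to 2,5-dihydrofuran-type cyclic allylic ethers. The cyclobutanone ring is closed by the cycloaddition itself, both new bonds arriving on one face of the alkene (suprafacial), so the four/five ring fusion can only be cis. C3 and C4 are created together: their mutual relation (C6 cis to C7) is fixed by the suprafacial addition, and their relation to C2 by approach of the ketene to the face of the nearly flat dihydrofuran opposite to the aryl group (substrate control from C2). The step needs facial selectivity, which the C2 aryl group secures, and regioselectivity (C7 to C4), which is expected because the shorter, leading bond forms at the alkene carbon remote from the substituted C2 while the bulky CCl2 end forms its longer bond next to it; this preference may be modest, the isomers would be separated, and the other one is not lost (see the fallback). It also needs chemoselectivity for the alkene over the ring oxygen and the electron-rich arene: DME binds the ZnCl2 formed, and slow addition of 9 keeps the ketene concentration low so that oligomerisation does not outrun the cycloaddition.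

Step 7
Reactants: 11 dichlorocyclobutanone
Product: 12 methyl (3R,4S,5S)-5-Ar-4-(dichloromethyl)oxolane-3-carboxylate
Conditions: NaOMe (0.2 equiv), MeOH–THF, −10 to 0 °C; AcOH quench
Reagents that add atoms: methanol, CO
Why: Haloform-type cleavage: methoxide adds to the strained, dichloro-activated ketone C7 and the adduct expels C6 as a dichloromethyl carbanion, which methanol protonates and so regenerates methoxide. C3 and C4 are not touched, and cold, substoichiometric base protects the C4–H that is now α to an ester and β to O1.

Step 8
Reactants: 12 dichloromethyl ester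
Product: 13 methyl (3R,4S,5S)-5-Ar-4-formyloxolane-3-carboxylate
Conditions: AgNO3, 2,6-lutidine, THF–H2O, 50 °C
Reagents that add atoms: water, O
Why: Silver-assisted hydrolysis of a geminal dichloride to an aldehyde: Ag+ removes chloride with help from the cis ester carbonyl (five-membered participation), and the second chloride leaves from the resulting α-chloro ether. The buffer spares the benzylic ether and the silyl ether; 13 is taken on crude because C3–H is now α to an aldehyde.

Step 9
Reactants: 13 aldehyde ester
Product: 15 (3aR,4S,6aR)-4-Ar-tetrahydro-1H,3H-furo[3,4-c]furan-1-one (cis-fused lactone C7(=O)–O–C6H2), via hydroxy ester 14 (not isolated)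
Conditions: NaBH4, MeOH, 0 °C; then PPTS (cat.), CH2Cl2, rt
Reagents that add atoms: none
Why: Chemoselective borohydride reduction of the aldehyde in the presence of the ester, then lactonisation of the γ-hydroxy ester. Only the cis isomer can close to the bicyclic lactone, so any epimerised material stays behind as an open hydroxy ester and is removed.

Step 10
Reactants: 16 4-bromo-2,6-dimethoxyphenol
Product: 17 (4-bromo-2,6-dimethoxyphenoxy)triisopropylsilane (Ar–Br)
Conditions: i-Pr3SiCl, imidazole, DMF, 40 °C
Reagents that add atoms: triisopropylsilyl chloride, CC(C)[Si](Cl)(C(C)C)C(C)C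
Why: Phenol silylation as in step 1; the silyl ether is stable to the halogen–metal exchange that follows.

Step 11
Reactants: 15 cis-fused lactone; 17 Ar–Br
Product: 19 Ar-[(3R,4R,5S)-5-Ar-4-(hydroxymethyl)oxolan-3-yl]methanone (bis-O-triisopropylsilyl ciwujiatone), via aryllithium 18 (not isolated)
Conditions: 17, n-BuLi, THF, −78 °C; then 15, THF, −78 °C; aq. NH4Cl at −78 °C
Reagents that add atoms: none
Why: Bromine–lithium exchange, then addition of the aryllithium to the lactone carbonyl C7; the lithium hemiketal alkoxide persists at −78 °C and blocks a second addition. The cold quench releases the γ-hydroxy ketone with C3 and C4 as they were held in the lactone.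

Step 12
Reactants: 19 bis-O-triisopropylsilyl ciwujiatone
Product: 20 ciwujiatone, (4-hydroxy-3,5-dimethoxyphenyl)[(3R,4R,5S)-5-(4-hydroxy-3,5-dimethoxyphenyl)-4-(hydroxymethyl)oxolan-3-yl]methanone
Conditions: Bu4NF, AcOH, THF, 0 °C
Reagents that add atoms: none
Why: Fluoride cleaves both aryl silyl ethers; acetic acid buffers the phenoxide and fluoride basicity so that C4 is not epimerised and O1 is not eliminated.

## Compound list

1 | syringaldehyde | COc1cc(C=O)cc(OC)c1O | starting material
2 | 3,5-dimethoxy-4-[(triisopropylsilyl)oxy]benzaldehyde | COc1cc(C=O)cc(OC)c1O[Si](C(C)C)(C(C)C)C(C)C | intermediate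
3 | vinylmagnesium bromide | C=C[Mg]Br | starting material
4 | rac-1-Ar-prop-2-en-1-ol | COc1cc(cc(OC)c1O[Si](C(C)C)(C(C)C)C(C)C)C(O)C=C | intermediate
5 | (S)-1-Ar-prop-2-en-1-ol | COc1cc(cc(OC)c1O[Si](C(C)C)(C(C)C)C(C)C)[C@@H](O)C=C | intermediate
6 | allyl bromide | C=CCBr | starting material
7 | (S)-3-(allyloxy)-3-Ar-prop-1-ene | COc1cc(cc(OC)c1O[Si](C(C)C)(C(C)C)C(C)C)[C@@H](OCC=C)C=C | intermediate
8 | (2S)-2-Ar-2,5-dihydrofuran | COc1cc(cc(OC)c1O[Si](C(C)C)(C(C)C)C(C)C)[C@H]1OCC=C1 | intermediate
9 | trichloroacetyl chloride | ClC(=O)C(Cl)(Cl)Cl | starting material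
10 | dichloroketene | ClC(Cl)=C=O | intermediate (not isolated)
11 | (1S,2S,5R)-2-Ar-7,7-dichloro-3-oxabicyclo[3.2.0]heptan-6-one | COc1cc(cc(OC)c1O[Si](C(C)C)(C(C)C)C(C)C)[C@H]1OC[C@@H]2C(=O)C(Cl)(Cl)[C@H]12 | intermediate
12 | methyl (3R,4S,5S)-5-Ar-4-(dichloromethyl)oxolane-3-carboxylate | COc1cc(cc(OC)c1O[Si](C(C)C)(C(C)C)C(C)C)[C@H]1OC[C@H](C(=O)OC)[C@@H]1C(Cl)Cl | intermediate
13 | methyl (3R,4S,5S)-5-Ar-4-formyloxolane-3-carboxylate | COc1cc(cc(OC)c1O[Si](C(C)C)(C(C)C)C(C)C)[C@H]1OC[C@H](C(=O)OC)[C@@H]1C=O | intermediate
14 | methyl (3R,4R,5S)-5-Ar-4-(hydroxymethyl)oxolane-3-carboxylate | COc1cc(cc(OC)c1O[Si](C(C)C)(C(C)C)C(C)C)[C@H]1OC[C@H](C(=O)OC)[C@@H]1CO | intermediate (not isolated)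
15 | (3aR,4S,6aR)-4-Ar-tetrahydro-1H,3H-furo[3,4-c]furan-1-one | COc1cc(cc(OC)c1O[Si](C(C)C)(C(C)C)C(C)C)[C@H]1OC[C@@H]2C(=O)OC[C@H]12 | intermediate
16 | 4-bromo-2,6-dimethoxyphenol | COc1cc(Br)cc(OC)c1O | starting material
17 | (4-bromo-2,6-dimethoxyphenoxy)triisopropylsilane | COc1cc(Br)cc(OC)c1O[Si](C(C)C)(C(C)C)C(C)C | intermediate
18 | {3,5-dimethoxy-4-[(triisopropylsilyl)oxy]phenyl}lithium | [Li]c1cc(OC)c(O[Si](C(C)C)(C(C)C)C(C)C)c(OC)c1 | intermediate (not isolated)
19 | bis-O-triisopropylsilyl ciwujiatone | COc1cc(C(=O)[C@H]2CO[C@H](c3cc(OC)c(O[Si](C(C)C)(C(C)C)C(C)C)c(OC)c3)[C@H]2CO)cc(OC)c1O[Si](C(C)C)(C(C)C)C(C)C | intermediate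
20 | ciwujiatone | COc1cc(C(=O)[C@H]2CO[C@H](c3cc(OC)c(O)c(OC)c3)[C@H]2CO)cc(OC)c1O | target

## Step count and least certain steps

Total step count: 12. Longest linear sequence: 11 steps (steps 1–9, 11 and 12); step 10 is a one-step branch for the second aryl unit.

**Step 6 (key step).**
- What may go wrong: incomplete regiocontrol. Both alkene carbons are secondary and each is flanked by a C–O carbon, so the ketene carbonyl carbon may bond to C3 as well as to C4. The alkene is also inductively deactivated, so ketene oligomerisation and Lewis-acid opening of the allylic, benzylic C2–O1 bond can compete with a slow cycloaddition.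
- Fallback (from 8, back at 19): the regioisomer is not discarded but carried through a parallel sequence in which the ester and dichloromethyl groups exchange roles.
  - From 8 the same cycloaddition gives the regioisomeric 4-Ar-7,7-dichloro-3-oxabicyclo[3.2.0]heptan-6-one F1, with the carbonyl on C3.
  - NaOMe (cat.) in MeOH opens it to methyl 2-Ar-4-(dichloromethyl)oxolane-3-carboxylate F2.
  - AgNO3 and 2,6-lutidine in aqueous THF give methyl 2-Ar-4-formyloxolane-3-carboxylate F3.
  - Aryllithium 18 at −78 °C adds to the aldehyde C7, and the alkoxide closes onto the cis ester to the 4,8-diaryl-3,7-dioxabicyclo[3.3.0]octan-2-one F4.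
  - LiAlH4 reduces the lactone to the diol F5 (C6 as CH2OH, C7 as the benzylic carbinol).
  - Activated MnO2 oxidises only the benzylic alcohol, which gives 19.

**Step 8.**
- What may go wrong: slow ionisation of a dichloromethyl group that has no activating substituent of its own. Prolonged heating would bring epimerisation at C3 (now α to an aldehyde) or at C4, and acid-induced loss of the silyl group.
- Fallback (from 11, back at 15): the dichloromethyl group is avoided and C6–C7 is cut oxidatively.
  - Zn in AcOH dechlorinates 11 to 2-Ar-3-oxabicyclo[3.2.0]heptan-6-one F6.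
  - LDA and Me3SiCl in THF at −78 °C give, by kinetic deprotonation at the CH2 group C6, the trimethylsilyl enol ether F7.
  - Ozonolysis (CH2Cl2–MeOH, −78 °C, then Me2S) cleaves C6=C7 to the aldehyde acid, which closes to the hydroxy lactone F8.
  - NaBH4 in THF–aq. NaHCO3, then acidification, gives 15.

**Step 11.**
- What may go wrong: over-addition if the hemiketal alkoxide collapses before the quench. Alternatively the aryllithium may deprotonate C4, after which β-elimination of O1 opens the oxolane.
- Fallback (from 15, back at 20): the aryl group is added to a Weinreb amide instead of the lactone.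
  - MeNH(OMe)·HCl and Me3Al in CH2Cl2 open 15 to the hydroxy Weinreb amide F9.
  - Et3SiCl and imidazole give its triethylsilyl ether F10.
  - Aryllithium 18 at −78 °C gives, through the stable chelate, the silylated ketone F11.
  - Bu4NF and AcOH, as in step 12, remove all three silyl groups and give 20.

**Step 3.**
- What may go wrong: weak discrimination or erosion of enantiopurity. The monosubstituted vinyl group is epoxidised slowly, and the titanium alkoxide can ionise the electron-rich benzylic, allylic alcohol, which would racemise or transpose the recovered enantiomer.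
- Fallback (from 4, back at 5): resolution by enzymatic acyl transfer instead of epoxidation. Immobilised Candida antarctica lipase B with vinyl acetate in t-BuOMe should acetylate the (R)-enantiomer to the (R)-acetate F12 and leave 5, which is separated by chromatography.

## Further compounds

F1 | step 6 | 4-Ar-7,7-dichloro-3-oxabicyclo[3.2.0]heptan-6-one (regioisomer of 11, carbonyl on C3) | COc1cc(cc(OC)c1O[Si](C(C)C)(C(C)C)C(C)C)[C@H]1OC[C@@H]2C(Cl)(Cl)C(=O)[C@H]12
F2 | step 6 | methyl 2-Ar-4-(dichloromethyl)oxolane-3-carboxylate | COc1cc(cc(OC)c1O[Si](C(C)C)(C(C)C)C(C)C)[C@H]1OC[C@H](C(Cl)Cl)[C@@H]1C(=O)OC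
F3 | step 6 | methyl 2-Ar-4-formyloxolane-3-carboxylate | COc1cc(cc(OC)c1O[Si](C(C)C)(C(C)C)C(C)C)[C@H]1OC[C@H](C=O)[C@@H]1C(=O)OC
F4 | step 6 | 4,8-di-Ar-3,7-dioxabicyclo[3.3.0]octan-2-one (C7 epimers) | COc1cc(cc(OC)c1O[Si](C(C)C)(C(C)C)C(C)C)[C@H]1OC[C@@H]2C(OC(=O)[C@H]12)c1cc(OC)c(O[Si](C(C)C)(C(C)C)C(C)C)c(OC)c1
F5 | step 6 | Ar-[5-Ar-4-(hydroxymethyl)oxolan-3-yl]methanol (C7 epimers) | COc1cc(C(O)[C@H]2CO[C@H](c3cc(OC)c(O[Si](C(C)C)(C(C)C)C(C)C)c(OC)c3)[C@H]2CO)cc(OC)c1O[Si](C(C)C)(C(C)C)C(C)C
F6 | step 8 | 2-Ar-3-oxabicyclo[3.2.0]heptan-6-one | COc1cc(cc(OC)c1O[Si](C(C)C)(C(C)C)C(C)C)[C@H]1OC[C@@H]2C(=O)C[C@H]12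
F7 | step 8 | 2-Ar-6-(trimethylsilyloxy)-3-oxabicyclo[3.2.0]hept-6-ene | COc1cc(cc(OC)c1O[Si](C(C)C)(C(C)C)C(C)C)[C@H]1OC[C@@H]2C(O[Si](C)(C)C)=C[C@H]12
F8 | step 8 | 4-Ar-3-hydroxy-tetrahydro-1H,3H-furo[3,4-c]furan-1-one (lactol epimers) | COc1cc(cc(OC)c1O[Si](C(C)C)(C(C)C)C(C)C)[C@H]1OC[C@@H]2C(=O)OC(O)[C@H]12
F9 | step 11 | (3R,4R,5S)-5-Ar-4-(hydroxymethyl)-N-methoxy-N-methyloxolane-3-carboxamide | CON(C)C(=O)[C@H]1CO[C@H](c2cc(OC)c(O[Si](C(C)C)(C(C)C)C(C)C)c(OC)c2)[C@H]1CO
F10 | step 11 | triethylsilyl ether of F9 | CON(C)C(=O)[C@H]1CO[C@H](c2cc(OC)c(O[Si](C(C)C)(C(C)C)C(C)C)c(OC)c2)[C@H]1CO[Si](CC)(CC)CC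
F11 | step 11 | O6-triethylsilyl ether of 19 | COc1cc(C(=O)[C@H]2CO[C@H](c3cc(OC)c(O[Si](C(C)C)(C(C)C)C(C)C)c(OC)c3)[C@H]2CO[Si](CC)(CC)CC)cc(OC)c1O[Si](C(C)C)(C(C)C)C(C)C
F12 | step 3 | (R)-1-Ar-prop-2-en-1-yl acetate | COc1cc(cc(OC)c1O[Si](C(C)C)(C(C)C)C(C)C)[C@H](OC(C)=O)C=C
A1 | alternative 1 | exo-aryl, exo-menthyloxy 3,7-dioxabicyclo[3.3.0]octanone (aryl = 4-allyloxy-3,5-dimethoxyphenyl; lactone carbonyl C6, acetal carbon C7) | COc1cc(cc(OC)c1OCC=C)[C@H]1OC[C@@H]2[C@@H](O[C@H]3C[C@@H](C)CC[C@@H]3C(C)C)OC(=O)[C@H]12
A2 | alternative 1 | (5S)-5-[(1S,2R,5S)-menthyloxy]furan-2(5H)-one | O=C1C=C[C@@H](O[C@H]2C[C@@H](C)CC[C@@H]2C(C)C)O1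
A3 | alternative 1 | {[chloro(4-allyloxy-3,5-dimethoxyphenyl)methoxy]methyl}trimethylsilane (racemic) | COc1cc(cc(OC)c1OCC=C)C(Cl)OC[Si](C)(C)C
A4 | alternative 1 | carbonyl ylide ArCH=O(+)–CH2(−) (aryl = 4-allyloxy-3,5-dimethoxyphenyl) | COc1cc(cc(OC)c1OCC=C)C=[O+][CH2-]
A5 | alternative 2 | bis-O-tert-butyldimethylsilyl ciwujiatone | COc1cc(cc(OC)c1O[Si](C)(C)C(C)(C)C)[C@H]1OC[C@H](C(=O)c2cc(OC)c(O[Si](C)(C)C(C)(C)C)c(OC)c2)[C@@H]1CO
A6 | alternative 2 | 5-aryl-3-[aryl(methoxymethoxy)methyl]-2,3-dihydrofuran (aryl = 4-tert-butyldimethylsilyloxy-3,5-dimethoxyphenyl) | COc1cc(cc(OC)c1O[Si](C)(C)C(C)(C)C)[C@@H](OCOC)[C@H]1COC(=C1)c1cc(OC)c(O[Si](C)(C)C(C)(C)C)c(OC)c1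
A7 | alternative 3 | cis-fused oxolane–oxasilinane (C6 as Si–CH2 on C3, C7 as Si–O–CH(aryl) on C4) | COc1cc(cc(OC)c1O[Si](C)(C)C(C)(C)C)[C@H]1OC[C@@H]2[C@H](c3cc(OC)c(O[Si](C)(C)C(C)(C)C)c(OC)c3)O[Si](C)(C)C[C@H]12
A8 | alternative 3 | (bromomethyl)dimethylsilyl ether of aryl[(5S)-5-aryl-2,5-dihydrofuran-3-yl]methanol (aryl = 4-tert-butyldimethylsilyloxy-3,5-dimethoxyphenyl) | COc1cc(cc(OC)c1O[Si](C)(C)C(C)(C)C)[C@H]1OCC(=C1)[C@@H](O[Si](C)(C)CBr)c1cc(OC)c(O[Si](C)(C)C(C)(C)C)c(OC)c1
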